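**Retrosynthetic overview**
1. Ring B is a hydroquinone whose hydroxyl-bearing carbons C2' and C5' are para to each other, with the C4' methoxy group next to C5'. The C5' oxygen is therefore cut last: hydroquinone ⇐ methoxy-para-quinone ⇐ C5' dimethyl monoketal ⇐ 2'-hydroxy-4'-methoxyphenyl flavone (anodic methoxylation, two C5'–O bonds).
2. The free C2' phenol comes from its benzyl ether by hydrogenolysis, and the C3 methyl ether from O-methylation of the flavonol.
3. Ring C (O1–C2 and C3–O bonds) is cut by an Algar–Flynn–Oyamada transform to an ortho-hydroxyaryl enone (chalcone). A Claisen–Schmidt transform then cuts the chalcone to a ring A acetophenone and a ring B aldehyde.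
4. The C3 methoxy group is not brought in as a methoxyacetyl unit, because methoxyacetyl chloride loses CO under AlCl3 and then alkylates rather than acylates electron-rich arenes.
5. Ring order: rings A and B are bought, ring C is the only ring formed (step 3), and no ring is formed after it.

Key step: step 6

Remark: flavone numbering is used throughout (ring C: O1, C2, C3, C4; ring A: C4a to C8a; ring B: C1' to C6'). The target has no stereocentre, so the only stereochemical element of the route is the E alkene of the chalcone.

**Step 1**
Reactants: 1 2-hydroxy-4-methoxybenzaldehyde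
Product: 2 2-(benzyloxy)-4-methoxybenzaldehyde
Conditions: BnBr, K2CO3, DMF, 60 °C
Reagents that add atoms: benzyl bromide, BrCc1ccccc1
Why: Williamson ether synthesis on the only acidic OH masks the future C2' phenol, whose phenoxide would otherwise deactivate the aldehyde in the aldol step and be attacked by alkaline peroxide in step 3.

**Step 2**
Reactants: 2 2-(benzyloxy)-4-methoxybenzaldehyde; 3 1-(2-hydroxy-3,4-dimethoxyphenyl)ethanone
Product: 4 (E)-3-[2-(benzyloxy)-4-methoxyphenyl]-1-(2-hydroxy-3,4-dimethoxyphenyl)prop-2-en-1-one
Conditions: KOH, EtOH, rt
Reagents that add atoms: none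
Why: Claisen–Schmidt condensation, in which the methyl ketone enolate adds to the non-enolisable aldehyde and E1cB loss of water gives the conjugated enone as its more stable E isomer, the strongly basic medium holding the product as the open chalcone phenoxide.

**Step 3**
Reactants: 4 (E)-3-[2-(benzyloxy)-4-methoxyphenyl]-1-(2-hydroxy-3,4-dimethoxyphenyl)prop-2-en-1-one
Product: 5 2-[2-(benzyloxy)-4-methoxyphenyl]-3-hydroxy-7,8-dimethoxychromen-4-one
Conditions: 30% aq H2O2, NaOH, MeOH, 0 °C to rt
Reagents that add atoms: hydrogen peroxide, OO
Why: Algar–Flynn–Oyamada reaction, in which the ring A phenoxide closes the O1–C2 bond by 6-endo conjugate addition while the α-carbon is oxygenated by hydroperoxide and further oxidant dehydrogenates ring C to the flavonol, six-ring closure being the normal course when the future C5 carries only hydrogen.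

**Step 4**
Reactants: 5 2-[2-(benzyloxy)-4-methoxyphenyl]-3-hydroxy-7,8-dimethoxychromen-4-one
Product: 6 2-[2-(benzyloxy)-4-methoxyphenyl]-3,7,8-trimethoxychromen-4-one
Conditions: MeI, K2CO3, acetone, reflux
Reagents that add atoms: iodomethane, CI
Why: Williamson O-methylation of the acidic enolic 3-OH, the only free hydroxyl group of 5, fixes the C3 methyl ether of the target.

**Step 5**
Reactants: 6 2-[2-(benzyloxy)-4-methoxyphenyl]-3,7,8-trimethoxychromen-4-one
Product: 7 2-(2-hydroxy-4-methoxyphenyl)-3,7,8-trimethoxychromen-4-one
Conditions: H2 (1 atm), Pd/C, EtOAc–MeOH, rt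
Reagents that add atoms: none
Why: Catalytic hydrogenolysis cleaves the benzylic C–O bond selectively, because the tetrasubstituted C2=C3 bond belongs to the vinylogous ester of the chromone and is not reduced at one atmosphere and room temperature.

**Step 6**
Reactants: 7 2-(2-hydroxy-4-methoxyphenyl)-3,7,8-trimethoxychromen-4-one
Product: 9 2-(3,3,4-trimethoxy-6-oxocyclohexa-1,4-dien-1-yl)-3,7,8-trimethoxychromen-4-one, via 5'-methoxyphenol 8 (not isolated)
Conditions: glassy carbon anode, Pt cathode, undivided cell, 0.1 M LiClO4, MeOH, constant current, about 4.2 F/mol, 0 °C to rt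
Reagents that add atoms: methanol, CO
Why: This is the anodic methoxylation of a para-unsubstituted phenol to a para-quinone dimethyl monoketal, a known four-electron phenol oxidation whose chemical counterpart uses PhI(OAc)2 in methanol. Phenol 7 loses two electrons and the O–H proton to give a phenoxonium ion, methanol adds at C5' and tautomerisation gives the para-methoxyphenol 8, which is easier to oxidise than 7, so it loses two more electrons and a proton and a second methanol traps the oxygen-stabilised cation at the same carbon, while the released protons are discharged as hydrogen at the cathode. Two C5'–O bonds are formed, no ring is closed and no stereocentre arises, because C5' of 9 carries two identical methoxy groups. The chemoselectivity needed is secured by the free ring B phenol being the best donor in the molecule: ring A is drained by the C4 carbonyl para to its C7 methoxy group and by O1 being tied up in a vinylogous ester, the C2=C3 enol ether is conjugated to the same carbonyl, and dienone 9 is harder to oxidise than either phenol, so charge control stops the reaction at the ketal. The regioselectivity needed is para over ortho trapping: the phenoxonium charge sits on C1', C3' and C5', of which C1' is quaternary, C3' is wedged between two oxygen substituents and C5' is an open CH, and in the second oxidation the new C5' methoxy group itself localises the charge at C5'. Dilute neutral solution favours the two-electron cationic path over phenoxyl radical coupling, and the undivided cell keeps the bulk neutral so that the ketal survives.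

**Step 7**
Reactants: 9 2-(3,3,4-trimethoxy-6-oxocyclohexa-1,4-dien-1-yl)-3,7,8-trimethoxychromen-4-one
Product: 11 diplotrin A [2-(2,5-dihydroxy-4-methoxyphenyl)-3,7,8-trimethoxychromen-4-one], via methoxyquinone 10 (not isolated)
Conditions: p-TsOH·H2O (20 mol %), THF–H2O, rt to 40 °C until 9 is consumed; then Na2S2O4, H2O, N2, rt
Reagents that add atoms: water, O
Why: Acid-catalysed ketal hydrolysis with a non-nucleophilic acid should release the C5' carbonyl before the vinylogous ester at C4' is touched, and the standard dithionite reduction of the para-quinone then delivers both ring B hydroxyl groups while the chromone and the four methyl ethers stay inert.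

**Compound list**
1 | 2-hydroxy-4-methoxybenzaldehyde | COc1ccc(C=O)c(O)c1 | starting material
2 | 2-(benzyloxy)-4-methoxybenzaldehyde | COc1ccc(C=O)c(OCc2ccccc2)c1 | intermediate
3 | 1-(2-hydroxy-3,4-dimethoxyphenyl)ethanone | CC(=O)c1ccc(OC)c(OC)c1O | starting material
4 | (E)-3-[2-(benzyloxy)-4-methoxyphenyl]-1-(2-hydroxy-3,4-dimethoxyphenyl)prop-2-en-1-one | COc1ccc(/C=C/C(=O)c2ccc(OC)c(OC)c2O)c(OCc2ccccc2)c1 | intermediate
5 | 2-[2-(benzyloxy)-4-methoxyphenyl]-3-hydroxy-7,8-dimethoxychromen-4-one | COc1ccc(-c2oc3c(OC)c(OC)ccc3c(=O)c2O)c(OCc2ccccc2)c1 | intermediate
6 | 2-[2-(benzyloxy)-4-methoxyphenyl]-3,7,8-trimethoxychromen-4-one | COc1ccc(-c2oc3c(OC)c(OC)ccc3c(=O)c2OC)c(OCc2ccccc2)c1 | intermediate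
7 | 2-(2-hydroxy-4-methoxyphenyl)-3,7,8-trimethoxychromen-4-one | COc1ccc(-c2oc3c(OC)c(OC)ccc3c(=O)c2OC)c(O)c1 | intermediate
8 | 2-(2-hydroxy-4,5-dimethoxyphenyl)-3,7,8-trimethoxychromen-4-one | COc1cc(O)c(-c2oc3c(OC)c(OC)ccc3c(=O)c2OC)cc1OC | intermediate
9 | 2-(3,3,4-trimethoxy-6-oxocyclohexa-1,4-dien-1-yl)-3,7,8-trimethoxychromen-4-one | COC1=CC(=O)C(c2oc3c(OC)c(OC)ccc3c(=O)c2OC)=CC1(OC)OC | intermediate
10 | 2-methoxy-5-(3,7,8-trimethoxy-4-oxochromen-2-yl)cyclohexa-2,5-diene-1,4-dione | COC1=CC(=O)C(c2oc3c(OC)c(OC)ccc3c(=O)c2OC)=CC1=O | intermediate
11 | diplotrin A, 2-(2,5-dihydroxy-4-methoxyphenyl)-3,7,8-trimethoxychromen-4-one | COc1cc(O)c(-c2oc3c(OC)c(OC)ccc3c(=O)c2OC)cc1O | target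

**Total step count:** 7. **Longest linear sequence:** 7 steps (1 to 11); acetophenone 3 enters as purchased in step 2.

**Steps most likely to fail**

**Step 6.**
- What may go wrong: the anode may be passivated by films from phenoxyl radical coupling. Part of the phenoxonium ion may be trapped ortho. Selectivity against ring A may erode as the cell voltage rises.
- Fallback: setting out from 7, the C5' oxygen would be delivered by an Elbs persulfate oxidation instead of at an electrode.
- With K2S2O8 in aqueous KOH–pyridine at 0 °C to rt, the phenoxide attacks the peroxide O–O bond through its para carbon C5'. This should give potassium 4-hydroxy-2-methoxy-5-(3,7,8-trimethoxy-4-oxochromen-2-yl)phenyl sulfate F1.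
- Unreacted 7 is extracted after neutralisation. Warming the aqueous sulfate in dilute HCl, with a little Na2SO3 against air oxidation, cleaves the sulfate ester.
- The route is rejoined at 11, bypassing 9 and 10.

**Step 3.**
- What may go wrong: the oxidative cyclisation may be diverted to five-ring closure or to cleavage of the enone. The ortho-benzyloxy group crowds the β-carbon and makes this more likely.
- Fallback: setting out from 4, ring C would be closed at the flavone level and C3 oxygenated separately.
- Catalytic I2 in DMSO at 120 °C (oxidative cyclisation of ortho-hydroxychalcones) should give 2-[2-(benzyloxy)-4-methoxyphenyl]-7,8-dimethoxychromen-4-one F2.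
- Dimethyldioxirane in acetone–CH2Cl2 at 0 °C should epoxidise the C2=C3 bond to the racemic cis-fused flavone 2,3-epoxide F3.
- A trace of p-TsOH then opens the oxirane at the oxygen-stabilised benzylic C2. After loss of the C3 proton this gives flavonol 5, where the route is rejoined.

**Step 7.**
- What may go wrong: ionisation of the electron-poor ketal may be sluggish, so that the stronger acid then needed also hydrolyses the vinylogous ester at C4'. Reduction before hydrolysis is complete would aromatise the ring with loss of only one methanol.
- Fallback: setting out from 9, the ketal would be unmasked by a reduction and oxidation pair instead of by hydrolysis.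
- Zn dust in AcOH–THF reduces the dienone, which aromatises with loss of one methanol to the para-methoxyphenol 8, now isolated.
- (NH4)2Ce(NO3)6 in aqueous MeCN at 0 °C then performs an oxidative demethylation. Water adds at C5' of the oxidised ring and methanol leaves, giving quinone 10 quickly and without long exposure to acid.
- The route is rejoined at 10, and dithionite reduction as in step 7 leads to 11. No compound outside the compound list is made on this way (F0).

**Further compounds**
F1 | step 6 | potassium 4-hydroxy-2-methoxy-5-(3,7,8-trimethoxy-4-oxochromen-2-yl)phenyl sulfate | COc1cc(O)c(-c2oc3c(OC)c(OC)ccc3c(=O)c2OC)cc1OS(=O)(=O)[O-].[K+]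
F2 | step 3 | 2-[2-(benzyloxy)-4-methoxyphenyl]-7,8-dimethoxychromen-4-one | COc1ccc(-c2cc(=O)c3ccc(OC)c(OC)c3o2)c(OCc2ccccc2)c1
F3 | step 3 | 1a-[2-(benzyloxy)-4-methoxyphenyl]-3,4-dimethoxy-1a,7a-dihydro-7H-oxireno[2,3-b]chromen-7-one (racemic cis-fused 2,3-epoxide of F2, one enantiomer drawn) | COc1ccc([C@]23Oc4c(OC)c(OC)ccc4C(=O)[C@H]2O3)c(OCc2ccccc2)c1
F0 | step 7 | none | none
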